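**Plan**

- Retrosynthetic cuts, in order: the two benzoate C–O bonds (O5, O7); the C1–C7 bond (carbonylation of a C1 enol triflate); the ring bond C2–C3 (aldol); the CH3–C1 bond (methyl Grignard on an L-arabinose lactol).
- Enabling feature: in the carbocycle C1(C7)=C2–C3–C4–C5–C6, the carbinol C3 is β to C1 once C1 is a ketone and C2 its methyl group, and C6/C5/C4 carry the C2/C3/C4 triol of L-arabinose.
- Forward: L-arabinose is protected (3,4-acetonide, 2-O-TIPS), extended by one methyl carbon and oxidised twice to a 1,5-keto-aldehyde. The only ring closes in step 7 by joining C2 to C3.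
- Stereochemistry: C4, C5, C6 come unchanged from arabinose C4, C3, C2. C3 is set in the aldol by the cis-fused dioxolane and the pseudoaxial C6 silyloxy group.
- The C1 ketone then carries C7 and the C1=C2 alkene through its kinetic enol triflate. The C5 benzoate is placed by axial-selective orthoester opening, and desilylation ends the route.

Key step: step 7

Numbering: ring atoms carry the target numbers throughout (C1 bears C7, C2 is the former methyl carbon, C3–C6 bear oxygen). With the ring numbered anticlockwise as seen from above, O3 and O6 point down and O4 and O5 point up.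
Assumption: lactol 5 (both anomers) and diol 8 (both carbinol epimers) are used as mixtures, because that carbon becomes the C1 carbonyl.

**Step 1**
Reactants: 1 L-arabinose
Product: 2 benzyl β-L-arabinopyranoside
Conditions: BnOH (excess), HCl (cat.), 50 °C; crystallise
Reagents that add atoms: benzyl alcohol, OCc1ccccc1
Why: Fischer glycosidation under thermodynamic control should favour the crystalline pyranoside with the axial benzyloxy group (anomeric effect), masking C1 as a hydrogenolysable acetal.

**Step 2**
Reactants: 2 benzyl β-L-arabinopyranoside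
Product: 3 benzyl 3,4-O-isopropylidene-β-L-arabinopyranoside
Conditions: Me2C(OMe)2, TsOH·H2O (cat.), acetone, rt
Reagents that add atoms: 2,2-dimethoxypropane, COC(C)(C)OC
Why: Acid-catalysed acetonide formation (transacetalisation) is selective for the cis-3,4-diol over the trans-diequatorial 2,3-diol, so only O2 stays free.

**Step 3**
Reactants: 3 benzyl 3,4-O-isopropylidene-β-L-arabinopyranoside
Product: 4 benzyl 3,4-O-isopropylidene-2-O-triisopropylsilyl-β-L-arabinopyranoside
Conditions: TIPSOTf, 2,6-lutidine, CH2Cl2, 0 °C → rt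
Reagents that add atoms: triisopropylsilyl trifluoromethanesulfonate, CC(C)[Si](C(C)C)(C(C)C)OS(=O)(=O)C(F)(F)F
Why: Silylation of the single free secondary hydroxyl with a silyl triflate and a hindered base; TIPS rather than TBS is chosen because it resists alkoxide-induced migration in step 5 and the aqueous acid of step 13 and shields C6–H in steps 7 and 9.

**Step 4**
Reactants: 4 benzyl 3,4-O-isopropylidene-2-O-triisopropylsilyl-β-L-arabinopyranoside
Product: 5 3,4-O-isopropylidene-2-O-triisopropylsilyl-L-arabinopyranose (lactol; anomer mixture)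
Conditions: H2 (1 atm), 10% Pd/C, EtOAc, rt
Reagents that add atoms: none
Why: Hydrogenolysis of the anomeric benzyl ether over palladium frees the lactol under neutral conditions that leave the acetonide and the silyl ether untouched.

**Step 5**
Reactants: 5 3,4-O-isopropylidene-2-O-triisopropylsilyl-L-arabinopyranose; 6 methylmagnesium bromide
Product: 8 6-deoxy-2,3-O-isopropylidene-4-O-triisopropylsilylhexitol (L-lyxo at C2–C4; C5 epimers), via open-chain aldehyde bromomagnesium alkoxide 7 (not isolated)
Conditions: MeMgBr (3.5 equiv), THF, 0 °C → rt; aq NH4Cl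
Reagents that add atoms: methylmagnesium bromide (6), C[Mg]Br
Why: Grignard addition to a lactol, in which the first equivalent deprotonates it, the ring-opened aldehyde alkoxide 7 is captured by a second equivalent, and the configuration of the new carbinol is immaterial because it is oxidised next.

**Step 6**
Reactants: 8 6-deoxy-2,3-O-isopropylidene-4-O-triisopropylsilylhexitol
Product: 10 6-deoxy-2,3-O-isopropylidene-4-O-triisopropylsilyl-L-lyxo-hexos-5-ulose (keto-aldehyde; ring numbering C2H3–C1(=O)–C6H(OTIPS)–C5H–C4H–C3H=O), via bis(dimethylalkoxysulfonium) dichloride 9 (not isolated)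
Conditions: (COCl)2, DMSO, CH2Cl2, −78 °C; i-Pr2NEt, −78 → −30 °C; pH 7 buffer; used crude
Reagents that add atoms: none
Why: Double Swern oxidation, in which both hydroxyls are held as alkoxysulfonium ions before any carbonyl is released, so that no hydroxy aldehyde can close to a lactol and over-oxidise, while the hindered amine at low temperature protects the α-alkoxy aldehyde centre from epimerisation.

**Step 7**
Reactants: 10 6-deoxy-2,3-O-isopropylidene-4-O-triisopropylsilyl-L-lyxo-hexos-5-ulose
Product: 11 (3R,4S,5S,6R)-3-hydroxy-4,5-(isopropylidenedioxy)-6-(triisopropylsilyloxy)cyclohexan-1-one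
Conditions: DBU (0.15 equiv), CH2Cl2, −20 °C; AcOH quench
Reagents that add atoms: none
Why: DBU reversibly removes a proton from the unhindered methyl group (C2) and the enolate adds to the C3 aldehyde, forming C2–C3 as an intramolecular aldol addition; the closest known reaction type is the base-mediated carbocyclisation of sugar-derived 1,5-dicarbonyl compounds to hydroxycyclohexanones, the carbanionic half of the Ferrier carbocyclisation. The six-membered ring closes in the Baldwin-favoured 6-(enolendo)-exo-trig mode, since both enolate carbons C1 and C2 end up in the ring and the aldehyde oxygen outside it. In the half-chair transition state the bulky C6 silyloxy group should sit pseudoaxial to avoid allylic strain with the enolate oxygen, which places C5–O axial and C4–O equatorial on the cis-fused dioxolane. The forming C2–C3 bond is then antiperiplanar to the C4–O bond and the aldehyde oxygen pseudoequatorial, away from the axial C5–O and anti to the enolate C=C, so the new C3–OH should be equatorial, trans to O4 and 1,3-trans to O5 (3R). The step needs site-selective enolisation and kinetic control: the methyl group is the only accessible acidic position (C6–H is shielded by TIPS, C4–H of the aldehyde is tertiary and part of the dioxolane), and catalytic base at low temperature with an acidic quench is meant to prevent dehydration, retro-aldol equilibration and β-elimination of O5.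

**Step 8**
Reactants: 11 (3R,4S,5S,6R)-3-hydroxy-4,5-(isopropylidenedioxy)-6-(triisopropylsilyloxy)cyclohexan-1-one
Product: 12 4,5-(isopropylidenedioxy)-3,6-bis(triisopropylsilyloxy)cyclohexan-1-one (ring centres as in 11)
Conditions: TIPSOTf, 2,6-lutidine, CH2Cl2, −78 → 0 °C
Reagents that add atoms: triisopropylsilyl trifluoromethanesulfonate, CC(C)[Si](C(C)C)(C(C)C)OS(=O)(=O)C(F)(F)F
Why: Silylation of the equatorial β-hydroxyl with TIPSOTf and 2,6-lutidine at low temperature is faster than enol silylation or β-elimination and gives a leaving group too poor to be lost from the enolate of step 9.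

**Step 9**
Reactants: 12 4,5-(isopropylidenedioxy)-3,6-bis(triisopropylsilyloxy)cyclohexan-1-one
Product: 14 4,5-(isopropylidenedioxy)-3,6-bis(triisopropylsilyloxy)cyclohex-1-en-1-yl trifluoromethanesulfonate, via lithium enolate 13 (not isolated)
Conditions: LiHMDS (1.2 equiv), THF, −78 °C; Comins' reagent, −78 → −40 °C
Reagents that add atoms: Comins' reagent (N-(5-chloropyridin-2-yl)-bis(trifluoromethanesulfonyl)imide), O=S(=O)(N(c1ccc(Cl)cn1)S(=O)(=O)C(F)(F)F)C(F)(F)F
Why: Kinetic enolate formation and O-triflation with Comins' reagent, in which LiHMDS should remove the axial C2–H of the methylene group rather than the TIPS-shielded C6–H, and the equatorial C3 silyloxy group is not aligned for E1cB loss at −78 °C.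

**Step 10**
Reactants: 14 4,5-(isopropylidenedioxy)-3,6-bis(triisopropylsilyloxy)cyclohex-1-en-1-yl trifluoromethanesulfonate
Product: 15 methyl 4,5-(isopropylidenedioxy)-3,6-bis(triisopropylsilyloxy)cyclohex-1-ene-1-carboxylate
Conditions: Pd(OAc)2 (5 mol%), PPh3 (10 mol%), Et3N, CO (1 atm), MeOH–DMF, rt → 40 °C
Reagents that add atoms: carbon monoxide, [C-]#[O+]; methanol, CO
Why: Palladium-catalysed alkoxycarbonylation of an enol triflate (oxidative addition, CO insertion, methanolysis of the acyl-palladium) installs C7 at C1 with the C1=C2 alkene fixed by the triflate.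

**Step 11**
Reactants: 15 methyl 4,5-(isopropylidenedioxy)-3,6-bis(triisopropylsilyloxy)cyclohex-1-ene-1-carboxylate
Product: 16 [4,5-(isopropylidenedioxy)-3,6-bis(triisopropylsilyloxy)cyclohex-1-en-1-yl]methanol
Conditions: DIBAL-H (3 equiv), CH2Cl2, −78 °C; Rochelle salt
Reagents that add atoms: none
Why: DIBAL-H reduces the conjugated ester in a 1,2-fashion to the allylic alcohol at −78 °C, and the acetonide and silyl ethers are inert to it.

**Step 12**
Reactants: 16 [4,5-(isopropylidenedioxy)-3,6-bis(triisopropylsilyloxy)cyclohex-1-en-1-yl]methanol; 17 benzoyl chloride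
Product: 18 [4,5-(isopropylidenedioxy)-3,6-bis(triisopropylsilyloxy)cyclohex-1-en-1-yl]methyl benzoate
Conditions: BzCl, pyridine, DMAP (cat.), CH2Cl2, 0 °C
Reagents that add atoms: benzoyl chloride (17), O=C(Cl)c1ccccc1
Why: Acylation (benzoylation under nucleophilic catalysis) of the only free hydroxyl, the primary allylic C7–OH.

**Step 13**
Reactants: 18 [4,5-(isopropylidenedioxy)-3,6-bis(triisopropylsilyloxy)cyclohex-1-en-1-yl]methyl benzoate
Product: 19 [4,5-dihydroxy-3,6-bis(triisopropylsilyloxy)cyclohex-1-en-1-yl]methyl benzoate (4,5-cis-diol)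
Conditions: TFA–H2O (9:1), CH2Cl2, 0 °C
Reagents that add atoms: none
Why: Acid-catalysed acetal hydrolysis, in which the cis-fused acetonide is cleaved by cold aqueous TFA while the secondary TIPS ethers and the benzoate survive, releasing only the 4,5-diol.

**Step 14**
Reactants: 19 [4,5-dihydroxy-3,6-bis(triisopropylsilyloxy)cyclohex-1-en-1-yl]methyl benzoate
Product: 21 [5-benzoyloxy-4-hydroxy-3,6-bis(triisopropylsilyloxy)cyclohex-1-en-1-yl]methyl benzoate, via cyclic methyl orthobenzoate 20 (not isolated)
Conditions: PhC(OMe)3, CSA (cat.), CH2Cl2, rt; then AcOH–H2O (4:1), rt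
Reagents that add atoms: trimethyl orthobenzoate, COC(OC)(OC)c1ccccc1; water, O
Why: Cyclic orthoester formation at the cis-diol followed by mild acid hydrolysis, which opens the 2-hydroxy-2-phenyl-1,3-dioxolane to the ester of the axial oxygen; with C6–OTIPS pseudoaxial (allylic 1,2-strain against the C1 substituent) the axial oxygen is O5, so the benzoate should land on C5 and the equatorial O4 stay free.

**Step 15**
Reactants: 21 [5-benzoyloxy-4-hydroxy-3,6-bis(triisopropylsilyloxy)cyclohex-1-en-1-yl]methyl benzoate
Product: 22 [(3R,4S,5R,6S)-5-benzoyloxy-3,4,6-trihydroxycyclohex-1-en-1-yl]methyl benzoate (CNP0198957.1)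
Conditions: HF·pyridine, pyridine, THF, 0 °C → rt
Reagents that add atoms: none
Why: Fluoride-mediated desilylation under acidic, buffered conditions (HF·pyridine) removes both TIPS ethers without the base-induced 1,2-acyl migration that a basic fluoride source could cause.

**Compound list**

1 | L-arabinose | O=C[C@H](O)[C@@H](O)[C@@H](O)CO | starting material
2 | benzyl β-L-arabinopyranoside | c1ccccc1CO[C@@H]1[C@H](O)[C@@H](O)[C@@H](O)CO1 | intermediate
3 | benzyl 3,4-O-isopropylidene-β-L-arabinopyranoside | c1ccccc1CO[C@@H]1[C@H](O)[C@H]2OC(C)(C)O[C@H]2CO1 | intermediate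
4 | benzyl 3,4-O-isopropylidene-2-O-triisopropylsilyl-β-L-arabinopyranoside | c1ccccc1CO[C@@H]1[C@H](O[Si](C(C)C)(C(C)C)C(C)C)[C@H]2OC(C)(C)O[C@H]2CO1 | intermediate
5 | 3,4-O-isopropylidene-2-O-triisopropylsilyl-L-arabinopyranose (lactol, anomer mixture) | OC1[C@H](O[Si](C(C)C)(C(C)C)C(C)C)[C@H]2OC(C)(C)O[C@H]2CO1 | intermediate
6 | methylmagnesium bromide | C[Mg]Br | starting material
7 | bromomagnesium alkoxide of aldehydo-3,4-O-isopropylidene-2-O-triisopropylsilyl-L-arabinose (not isolated) | O=C[C@H](O[Si](C(C)C)(C(C)C)C(C)C)[C@H]1OC(C)(C)O[C@H]1CO[Mg]Br | intermediate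
8 | 6-deoxy-2,3-O-isopropylidene-4-O-triisopropylsilylhexitol (L-lyxo at C2–C4, C5 epimers) | CC(O)[C@H](O[Si](C(C)C)(C(C)C)C(C)C)[C@H]1OC(C)(C)O[C@H]1CO | intermediate
9 | 1,5-bis(dimethylsulfonio-oxy) derivative of 8, dichloride (not isolated) | CC(O[S+](C)C)[C@H](O[Si](C(C)C)(C(C)C)C(C)C)[C@H]1OC(C)(C)O[C@H]1CO[S+](C)C.[Cl-].[Cl-] | intermediate
10 | 6-deoxy-2,3-O-isopropylidene-4-O-triisopropylsilyl-L-lyxo-hexos-5-ulose (keto-aldehyde) | CC(=O)[C@H](O[Si](C(C)C)(C(C)C)C(C)C)[C@H]1OC(C)(C)O[C@H]1C=O | intermediate
11 | (3R,4S,5S,6R)-3-hydroxy-4,5-(isopropylidenedioxy)-6-(triisopropylsilyloxy)cyclohexan-1-one | O=C1C[C@@H](O)[C@@H]2OC(C)(C)O[C@@H]2[C@H]1O[Si](C(C)C)(C(C)C)C(C)C | intermediate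
12 | 4,5-(isopropylidenedioxy)-3,6-bis(triisopropylsilyloxy)cyclohexan-1-one (ring centres as in 11) | O=C1C[C@@H](O[Si](C(C)C)(C(C)C)C(C)C)[C@@H]2OC(C)(C)O[C@@H]2[C@H]1O[Si](C(C)C)(C(C)C)C(C)C | intermediate
13 | lithium C1=C2 enolate of 12 (not isolated) | [Li]OC1=C[C@@H](O[Si](C(C)C)(C(C)C)C(C)C)[C@@H]2OC(C)(C)O[C@@H]2[C@H]1O[Si](C(C)C)(C(C)C)C(C)C | intermediate
14 | 4,5-(isopropylidenedioxy)-3,6-bis(triisopropylsilyloxy)cyclohex-1-en-1-yl trifluoromethanesulfonate | O=S(=O)(OC1=C[C@@H](O[Si](C(C)C)(C(C)C)C(C)C)[C@@H]2OC(C)(C)O[C@@H]2[C@H]1O[Si](C(C)C)(C(C)C)C(C)C)C(F)(F)F | intermediate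
15 | methyl 4,5-(isopropylidenedioxy)-3,6-bis(triisopropylsilyloxy)cyclohex-1-ene-1-carboxylate | COC(=O)C1=C[C@@H](O[Si](C(C)C)(C(C)C)C(C)C)[C@@H]2OC(C)(C)O[C@@H]2[C@H]1O[Si](C(C)C)(C(C)C)C(C)C | intermediate
16 | [4,5-(isopropylidenedioxy)-3,6-bis(triisopropylsilyloxy)cyclohex-1-en-1-yl]methanol | OCC1=C[C@@H](O[Si](C(C)C)(C(C)C)C(C)C)[C@@H]2OC(C)(C)O[C@@H]2[C@H]1O[Si](C(C)C)(C(C)C)C(C)C | intermediate
17 | benzoyl chloride | O=C(Cl)c1ccccc1 | starting material
18 | [4,5-(isopropylidenedioxy)-3,6-bis(triisopropylsilyloxy)cyclohex-1-en-1-yl]methyl benzoate | O=C(OCC1=C[C@@H](O[Si](C(C)C)(C(C)C)C(C)C)[C@@H]2OC(C)(C)O[C@@H]2[C@H]1O[Si](C(C)C)(C(C)C)C(C)C)c1ccccc1 | intermediate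
19 | [4,5-dihydroxy-3,6-bis(triisopropylsilyloxy)cyclohex-1-en-1-yl]methyl benzoate (4,5-cis; 3,4- and 5,6-trans) | O=C(OCC1=C[C@@H](O[Si](C(C)C)(C(C)C)C(C)C)[C@H](O)[C@H](O)[C@H]1O[Si](C(C)C)(C(C)C)C(C)C)c1ccccc1 | intermediate
20 | cyclic 4,5-O-(α-methoxybenzylidene) orthoester of 19 (not isolated; both orthoester epimers) | O=C(OCC1=C[C@@H](O[Si](C(C)C)(C(C)C)C(C)C)[C@@H]2OC(OC)(c3ccccc3)O[C@@H]2[C@H]1O[Si](C(C)C)(C(C)C)C(C)C)c1ccccc1 | intermediate
21 | [5-benzoyloxy-4-hydroxy-3,6-bis(triisopropylsilyloxy)cyclohex-1-en-1-yl]methyl benzoate | O=C(OCC1=C[C@@H](O[Si](C(C)C)(C(C)C)C(C)C)[C@H](O)[C@H](OC(=O)c2ccccc2)[C@H]1O[Si](C(C)C)(C(C)C)C(C)C)c1ccccc1 | intermediate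
22 | [(3R,4S,5R,6S)-5-benzoyloxy-3,4,6-trihydroxycyclohex-1-en-1-yl]methyl benzoate | O=C(OCC1=C[C@@H](O)[C@H](O)[C@H](OC(=O)c2ccccc2)[C@H]1O)c1ccccc1 | target

**Step count and risks**

Total step count: 15. Longest linear sequence: 15 steps (the route is fully linear from 1).

Steps most likely to fail:

1. Step 7. The ring closure may show poor facial selectivity at the aldehyde, or the aldol may equilibrate by retro-aldol toward the C3 epimer. The fallback sets out from 10 and returns at 11. The cyclisation is driven through to condensation (DBU, CH2Cl2, rt), which erases C3 as a stereocentre and should give 4,5-(isopropylidenedioxy)-6-(triisopropylsilyloxy)cyclohex-2-en-1-one F1. Weitz–Scheffer epoxidation (H2O2, NaOH, MeOH, 0 °C) should attack the face opposite the dioxolane and give the 2,3-epoxy ketone F2. Reductive opening at C2 with sodium phenylseleno(triethoxy)borate (PhSeSePh, NaBH4, EtOH, AcOH) should then give 11, with C3–O trans to O4 fixed by the epoxidation instead of the aldol.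

2. Step 14. The orthoester may open toward the other oxygen if the ring prefers the half-chair with C5–O equatorial, or the benzoate may migrate from O5 to O4. The fallback sets out from 19 and returns at 21. Dibutyltin oxide (toluene, reflux, water removed) should give the 4,5-O-dibutylstannylene acetal F3, which benzoyl chloride 17 acylates at the equatorial oxygen. This selectivity is complementary to that of orthoester opening, so it should deliver 21 in exactly the case where the orthoester route places the ester on O4.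

3. Step 9. Enolisation may go toward C6, or the C3 silyloxy group may be lost from the enolate by β-elimination. The fallback sets out from 12 and returns at 16, bypassing 14 and 15. Corey–Chaykovsky reaction with dimethylsulfonium methylide (Me3S+ I−, n-BuLi, THF, −10 °C) adds C7 as a nucleophile to C1 and should give the spiro-epoxide F4. Diethylaluminium 2,2,6,6-tetramethylpiperidide (toluene, 0 °C) should isomerise it to the allylic alcohol 16 by removing the more accessible C2–H.

**Further compounds**

F1 | step 7 | 4,5-(isopropylidenedioxy)-6-(triisopropylsilyloxy)cyclohex-2-en-1-one (C4–C6 as in 11) | O=C1C=C[C@@H]2OC(C)(C)O[C@@H]2[C@H]1O[Si](C(C)C)(C(C)C)C(C)C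
F2 | step 7 | 2,3-epoxy-4,5-(isopropylidenedioxy)-6-(triisopropylsilyloxy)cyclohexan-1-one (epoxide on the face opposite the dioxolane) | O=C1[C@H]2O[C@H]2[C@@H]3OC(C)(C)O[C@@H]3[C@H]1O[Si](C(C)C)(C(C)C)C(C)C
F3 | step 14 | 4,5-O-dibutylstannylene acetal of 19 | O=C(OCC1=C[C@@H](O[Si](C(C)C)(C(C)C)C(C)C)[C@@H]2O[Sn](CCCC)(CCCC)O[C@@H]2[C@H]1O[Si](C(C)C)(C(C)C)C(C)C)c1ccccc1
F4 | step 9 | C1 spiro-oxirane of 12 (oxirane CH2 = C7; spiro centre unassigned) | C1OC12C[C@@H](O[Si](C(C)C)(C(C)C)C(C)C)[C@@H]3OC(C)(C)O[C@@H]3[C@H]2O[Si](C(C)C)(C(C)C)C(C)C
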